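**Plan**
Numbering is eudesmane-type: ring A = C1–C5 and C10, ring B = C5–C10, C14 on C10, C15 on C4, C11 = carbinol carbon on C7; β is the face of the C14 methyl group.
Retrosynthetic cuts: the C3 ester; C4–OH and C3–H (back to a C3=C4 silyl enol ether); ring B at C8–C9 and C7–C8, so that C8 is carbon monoxide, C7 an alkenyl iodide (from a C6≡C7 alkyne) and C9 an aldehyde-derived carbene carbon; ring A at C4–C5 and C1–C10 (Diels–Alder).
Forward order: ring A first, from a 2-silyloxy diene and an (E)-enynal that already carries C6, C7 and C11–C13; then ring B by a palladium-catalysed carbonylative carbene ring closure; then Rubottom oxidation, ketone reduction, desilylation and esterification.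
Enabling feature: in ring B the C8 carbonyl lies between the vinylic C7 and the C9 methylene, and C9 hangs on the quaternary C10; a C8 acylpalladium can therefore migrate onto a C9 carbene, and the enolate formed has no β-hydrogen and can only be reduced to C9H2–C8(=O).
Stereochemistry: C5/C10 from the catalyst-controlled Diels–Alder reaction (trans from the E dienophile); C4 from α-face epoxidation anti to the axial C14 methyl; C3 from axial hydride delivery; the side-chain centre from (R)-2-methylbutanoic acid.

Key step: step 8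

Assumption: the (R)-configured oxazaborolidinium ion is taken to direct the diene to the enal face that leads to 9 as drawn; if the sense proves opposite, its (S)-enantiomer is used with no other change.

Step 1
Reactants: 1 3-methyl-3-(trimethylsilyloxy)but-1-yne
Product: 3 4-methyl-4-(trimethylsilyloxy)pent-2-ynal, via lithium acetylide 2 (not isolated)
Conditions: n-BuLi, THF, −78 °C; DMF, −78 → 0 °C; inverse quench into aq. KH2PO4
Reagents that add atoms: N,N-dimethylformamide, CN(C)C=O
Why: Formylation of a lithium acetylide with DMF should give the ynal, the buffered inverse quench keeping the liberated amine from adding to the triple bond.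

Step 2
Reactants: 3 4-methyl-4-(trimethylsilyloxy)pent-2-ynal; 4 2-(triphenyl-λ5-phosphanylidene)propanal
Product: 5 (2E)-2,6-dimethyl-6-(trimethylsilyloxy)hept-2-en-4-ynal
Conditions: CH2Cl2, 23 °C
Reagents that add atoms: none
Why: Wittig olefination with the stabilised ylide should take place at the more electrophilic ynal carbonyl and give the (E)-2-methyl enal, which fixes the dienophile geometry that becomes the trans C5/C10 relationship.

Step 3
Reactants: 6 pent-1-en-3-one
Product: 7 tert-butyl(dimethyl)[(3Z)-penta-1,3-dien-3-yloxy]silane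
Conditions: TBSOTf, Et3N, Et2O, 0 °C
Reagents that add atoms: tert-butyldimethylsilyl trifluoromethanesulfonate, CC(C)(C)[Si](C)(C)OS(=O)(=O)C(F)(F)F
Why: Silyl enol ether formation by soft enolisation of the ethyl ketone should give the Z enol ether, in which the methyl group points away from the vinyl unit as the s-cis diene conformer requires.

Step 4
Reactants: 5 (2E)-2,6-dimethyl-6-(trimethylsilyloxy)hept-2-en-4-ynal; 7 tert-butyl(dimethyl)[(3Z)-penta-1,3-dien-3-yloxy]silane
Product: 9 (1S,2R)-2-(3-hydroxy-3-methylbut-1-yn-1-yl)-1,3-dimethyl-4-oxocyclohexane-1-carbaldehyde, via silyl enol ether cycloadduct 8 (not isolated)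
Conditions: (R)-1-(2-methylphenyl)-3,3-diphenyltetrahydro-1H,3H-pyrrolo[1,2-c][1,3,2]oxazaborole (20 mol %), HNTf2 (17 mol %), CH2Cl2, −78 → −40 °C; then 1 M HCl, THF, 0 °C
Reagents that add atoms: none
Why: In this Lewis-acid-catalysed Diels–Alder reaction the enol-ether carbon of 7 (C4, bearing C15) bonds to the enal β-carbon (C5) and the CH2 terminus to C10, the E geometry of 5 is transferred suprafacially to the trans C5-alkynyl/C10-formyl relationship, and the chiral oxazaborolidinium ion shields one face of the coordinated enal to set C5 and C10 (the C4 methine is left unassigned because step 6 planarises it); aqueous acid then cleaves the enol ether and the trimethylsilyl ether.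

Step 5
Reactants: 9 (1S,2R)-2-(3-hydroxy-3-methylbut-1-yn-1-yl)-1,3-dimethyl-4-oxocyclohexane-1-carbaldehyde
Product: 11 (1S,2R)-2-[(1Z)-3-hydroxy-2-iodo-3-methylbut-1-en-1-yl]-1,3-dimethyl-4-oxocyclohexane-1-carbaldehyde, via alkenylstannane 10 (not isolated)
Conditions: [Cp*RuCl]4 (2.5 mol %), Bu3SnH, CH2Cl2, 23 °C; then I2, CH2Cl2, 0 °C
Reagents that add atoms: iodine, II
Why: Hydroxyl-directed ruthenium-catalysed trans-hydrostannation should place tin on C7 (next to the carbinol) and hydrogen on C6 from the opposite side, so that iododestannylation with retention gives the Z iodide with iodine cis to C5.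

Step 6
Reactants: 11 (1S,2R)-2-[(1Z)-3-hydroxy-2-iodo-3-methylbut-1-en-1-yl]-1,3-dimethyl-4-oxocyclohexane-1-carbaldehyde
Product: 12 (1S,2S)-4-(tert-butyldimethylsilyloxy)-2-[(1Z)-3-(tert-butyldimethylsilyloxy)-2-iodo-3-methylbut-1-en-1-yl]-1,3-dimethylcyclohex-3-ene-1-carbaldehyde
Conditions: TBSOTf (3 equiv), Et3N (4 equiv), CH2Cl2, 0 → 23 °C
Reagents that add atoms: tert-butyldimethylsilyl trifluoromethanesulfonate, CC(C)(C)[Si](C)(C)OS(=O)(=O)C(F)(F)F
Why: Silyl enol ether formation through the O-silyl oxocarbenium ion should give the more substituted C3=C4 enol ether, which masks the ketone and erases the C4 methine, while the tertiary alcohol is silylated in the same operation and the non-enolisable aldehyde is left free.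

Step 7
Reactants: 12 (1S,2S)-4-(tert-butyldimethylsilyloxy)-2-[(1Z)-3-(tert-butyldimethylsilyloxy)-2-iodo-3-methylbut-1-en-1-yl]-1,3-dimethylcyclohex-3-ene-1-carbaldehyde
Product: 13 N′-[(E)-{(1S,2R)-4-(tert-butyldimethylsilyloxy)-2-[(1Z)-3-(tert-butyldimethylsilyloxy)-2-iodo-3-methylbut-1-en-1-yl]-1,3-dimethylcyclohex-3-en-1-yl}methylidene]-4-methylbenzenesulfonohydrazide
Conditions: TsNHNH2, MgSO4, THF, 23 → 40 °C
Reagents that add atoms: 4-methylbenzenesulfonohydrazide, NNS(=O)(=O)c1ccc(C)cc1
Why: Hydrazone condensation at the only free carbonyl group (the C9 aldehyde) should give the N-tosylhydrazone needed for Bamford–Stevens release of the C9 diazoalkane.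

Step 8
Reactants: 13 N-tosylhydrazone of aldehyde 12
Product: 15 (5R,10R)-3,11-bis(tert-butyldimethylsilyloxy)eudesma-3,6-dien-8-one, via diazoalkane 14 (not isolated)
Conditions: Pd2(dba)3 (5 mol %), Xantphos (12 mol %), CO (1 atm), Cs2CO3, Et3SiH (slow addition), 1,4-dioxane, 85 °C
Reagents that add atoms: carbon monoxide, [C-]#[O+]
Why: Proposed new method: zerovalent palladium inserts into the C7–I bond, CO insertion gives the C8 acylpalladium iodide, the diazoalkane released from the hydrazone by base (Bamford–Stevens) is decomposed on that centre to a palladium carbene at C9, 1,2-migration of the acyl group to the carbene carbon forms C8–C9, and the resulting palladium enolate, which has no β-hydrogen because C10 is quaternary, is released by hydride transfer from Et3SiH and C–H reductive elimination. The closest known reaction type is the intermolecular palladium-catalysed three-component ketone synthesis from aryl iodides, CO and diazo compounds or N-tosylhydrazones by acyl migratory insertion (with silane termination for diazo esters), together with the carbene cross-coupling of tosylhydrazones with alkenyl halides. Ring B is closed as a six-membered carbocycle when the seven-membered chelate (palladium bound to C8 and C9) contracts in the migratory insertion, formally a 6-exo attack of C9 on the acyl carbon. No stereocentre is created: C5 and C10 are untouched, and the Z geometry of the iodide holds C8 on the same side of C6=C7 as C5. The step needs CO insertion to precede carbene capture (direct alkenyl–carbene coupling would give a five-membered ring), which the CO atmosphere and the slow thermal release of the diazoalkane should secure, and it needs the acylpalladium to meet no oxygen nucleophile, which silylation of the C11 hydroxyl and masking of C3 as the enol ether secure. Should the silane first reduce the acylpalladium to the C8 enal, addition of the diazoalkane to that aldehyde followed by 1,2-hydride shift with loss of N2 would deliver the same ketone.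

Step 9
Reactants: 15 (5R,10R)-3,11-bis(tert-butyldimethylsilyloxy)eudesma-3,6-dien-8-one
Product: 17 (4S,5R,10R)-4α,11-bis(tert-butyldimethylsilyloxy)eudesm-6-ene-3,8-dione, via silyloxy epoxide 16 (not isolated)
Conditions: mCPBA, NaHCO3, CH2Cl2, −20 → 0 °C
Reagents that add atoms: 3-chloroperbenzoic acid, OOC(=O)c1cccc(Cl)c1
Why: In this Rubottom oxidation the peracid should epoxidise the electron-rich tetrasubstituted enol ether rather than the enone, from the α face anti to the axial C14 methyl group, and 1,4-silyl migration opens the silyloxy epoxide to the 4α-silyloxy ketone, which sets C4.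

Step 10
Reactants: 17 (4S,5R,10R)-4α,11-bis(tert-butyldimethylsilyloxy)eudesm-6-ene-3,8-dione
Product: 18 (3S,4S,5R,10R)-3β-hydroxy-4α,11-bis(tert-butyldimethylsilyloxy)eudesm-6-en-8-one
Conditions: NaBH4, MeOH–CH2Cl2, −40 °C
Reagents that add atoms: none
Why: Borohydride reduction of the saturated α-silyloxy ketone should be faster than that of the hindered cross-conjugated enone, and axial hydride delivery from the α face, anti to the axial C15 methyl as in 4,4-dimethyl-3-ketones, gives the equatorial 3β alcohol and sets C3.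

Step 11
Reactants: 18 (3S,4S,5R,10R)-3β-hydroxy-4α,11-bis(tert-butyldimethylsilyloxy)eudesm-6-en-8-one
Product: 19 (3S,4S,5R,10R)-3β,4α,11-trihydroxyeudesm-6-en-8-one
Conditions: HF·pyridine, pyridine, THF, 0 → 40 °C
Reagents that add atoms: none
Why: Fluoride-mediated desilylation should remove both tertiary silyl ethers without touching the enone or any stereocentre.

Step 12
Reactants: 19 (3S,4S,5R,10R)-3β,4α,11-trihydroxyeudesm-6-en-8-one; 20 (2R)-2-methylbutanoic acid
Product: 21 (3S,4S,5R,10R)-4α,11-dihydroxy-8-oxoeudesm-6-en-3β-yl (2R)-2-methylbutanoate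
Conditions: DCC, DMAP (cat.), CH2Cl2, 0 → 23 °C
Reagents that add atoms: none
Why: Steglich esterification should acylate only the secondary C3 hydroxyl, the two tertiary alcohols being inert under these conditions, and the acyl stereocentre is carried in unchanged from 20.

**Compound list**
1 | 3-methyl-3-(trimethylsilyloxy)but-1-yne | C#CC(C)(C)O[Si](C)(C)C | starting material
2 | [3-methyl-3-(trimethylsilyloxy)but-1-yn-1-yl]lithium | [Li]C#CC(C)(C)O[Si](C)(C)C | intermediate (not isolated)
3 | 4-methyl-4-(trimethylsilyloxy)pent-2-ynal | O=CC#CC(C)(C)O[Si](C)(C)C | intermediate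
4 | 2-(triphenyl-λ5-phosphanylidene)propanal | CC(C=O)=P(c1ccccc1)(c1ccccc1)c1ccccc1 | starting material
5 | (2E)-2,6-dimethyl-6-(trimethylsilyloxy)hept-2-en-4-ynal | O=C/C(C)=C/C#CC(C)(C)O[Si](C)(C)C | intermediate
6 | pent-1-en-3-one | C=CC(=O)CC | starting material
7 | tert-butyl(dimethyl)[(3Z)-penta-1,3-dien-3-yloxy]silane | C=C/C(O[Si](C)(C)C(C)(C)C)=C/C | intermediate
8 | (1S,6R)-4-(tert-butyldimethylsilyloxy)-1,5-dimethyl-6-[3-methyl-3-(trimethylsilyloxy)but-1-yn-1-yl]cyclohex-3-ene-1-carbaldehyde (formyl and alkynyl trans; ring C5 unassigned) | CC(C)(C)[Si](C)(C)OC1=CC[C@](C)(C=O)[C@@H](C#CC(C)(C)O[Si](C)(C)C)C1C | intermediate (not isolated)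
9 | (1S,2R)-2-(3-hydroxy-3-methylbut-1-yn-1-yl)-1,3-dimethyl-4-oxocyclohexane-1-carbaldehyde (formyl and alkynyl trans; ring C3 unassigned) | O=C1CC[C@](C)(C=O)[C@@H](C#CC(C)(C)O)C1C | intermediate
10 | (1S,2R)-2-[(1Z)-3-hydroxy-3-methyl-2-(tributylstannyl)but-1-en-1-yl]-1,3-dimethyl-4-oxocyclohexane-1-carbaldehyde | O=C1CC[C@](C)(C=O)[C@@H](/C=C(\[Sn](CCCC)(CCCC)CCCC)C(C)(C)O)C1C | intermediate (not isolated)
11 | (1S,2R)-2-[(1Z)-3-hydroxy-2-iodo-3-methylbut-1-en-1-yl]-1,3-dimethyl-4-oxocyclohexane-1-carbaldehyde | O=C1CC[C@](C)(C=O)[C@@H](/C=C(\I)C(C)(C)O)C1C | intermediate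
12 | (1S,2S)-4-(tert-butyldimethylsilyloxy)-2-[(1Z)-3-(tert-butyldimethylsilyloxy)-2-iodo-3-methylbut-1-en-1-yl]-1,3-dimethylcyclohex-3-ene-1-carbaldehyde | CC(C)(C)[Si](C)(C)OC=1CC[C@](C)(C=O)[C@@H](/C=C(\I)C(C)(C)O[Si](C)(C)C(C)(C)C)C=1C | intermediate
13 | N′-[(E)-{(1S,2R)-4-(tert-butyldimethylsilyloxy)-2-[(1Z)-3-(tert-butyldimethylsilyloxy)-2-iodo-3-methylbut-1-en-1-yl]-1,3-dimethylcyclohex-3-en-1-yl}methylidene]-4-methylbenzenesulfonohydrazide | CC(C)(C)[Si](C)(C)OC=1CC[C@](C)(/C=N/NS(=O)(=O)c2ccc(C)cc2)[C@@H](/C=C(\I)C(C)(C)O[Si](C)(C)C(C)(C)C)C=1C | intermediate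
14 | tert-butyl{[(3R,4S)-4-(diazomethyl)-3-[(1Z)-3-(tert-butyldimethylsilyloxy)-2-iodo-3-methylbut-1-en-1-yl]-2,4-dimethylcyclohex-1-en-1-yl]oxy}dimethylsilane | CC(C)(C)[Si](C)(C)OC=1CC[C@](C)(C=[N+]=[N-])[C@@H](/C=C(\I)C(C)(C)O[Si](C)(C)C(C)(C)C)C=1C | intermediate (not isolated)
15 | (5R,10R)-3,11-bis(tert-butyldimethylsilyloxy)eudesma-3,6-dien-8-one (trans ring fusion, 5α-H, 10β-methyl) | CC(C)(C)[Si](C)(C)OC=1CC[C@]2(C)CC(=O)C(C(C)(C)O[Si](C)(C)C(C)(C)C)=C[C@H]2C=1C | intermediate
16 | (5R,10R)-3α,4α-epoxy-3β,11-bis(tert-butyldimethylsilyloxy)eudesm-6-en-8-one | CC(C)(C)[Si](C)(C)O[C@@]13CC[C@]2(C)CC(=O)C(C(C)(C)O[Si](C)(C)C(C)(C)C)=C[C@H]2[C@]1(C)O3 | intermediate (not isolated)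
17 | (4S,5R,10R)-4α,11-bis(tert-butyldimethylsilyloxy)eudesm-6-ene-3,8-dione | O=C1CC[C@]2(C)CC(=O)C(C(C)(C)O[Si](C)(C)C(C)(C)C)=C[C@H]2[C@]1(C)O[Si](C)(C)C(C)(C)C | intermediate
18 | (3S,4S,5R,10R)-3β-hydroxy-4α,11-bis(tert-butyldimethylsilyloxy)eudesm-6-en-8-one | O[C@H]1CC[C@]2(C)CC(=O)C(C(C)(C)O[Si](C)(C)C(C)(C)C)=C[C@H]2[C@]1(C)O[Si](C)(C)C(C)(C)C | intermediate
19 | (3S,4S,5R,10R)-3β,4α,11-trihydroxyeudesm-6-en-8-one | O[C@H]1CC[C@]2(C)CC(=O)C(C(C)(C)O)=C[C@H]2[C@]1(C)O | intermediate
20 | (2R)-2-methylbutanoic acid | CC[C@@H](C)C(=O)O | starting material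
21 | (3S,4S,5R,10R)-4α,11-dihydroxy-8-oxoeudesm-6-en-3β-yl (2R)-2-methylbutanoate | CC[C@@H](C)C(=O)O[C@H]1CC[C@]2(C)CC(=O)C(C(C)(C)O)=C[C@H]2[C@]1(C)O | target

**Step count**
Total steps: 12. Longest linear sequence: 11 steps (steps 1, 2 and 4–12; step 3 is a one-step branch).

**Steps most likely to fail**

Step 8 (Proposed new method). The acylpalladium may be captured by hydride before the carbene arrives, the alkenylpalladium may couple with the carbene before CO inserts, or the free carbene may rearrange by 1,2-shift. The fallback uses known chemistry, sets out from 12 and comes back at 15. Palladium-catalysed aminocarbonylation of the alkenyl iodide of 12 (Pd(OAc)2, Xantphos, CO 1 atm, N,O-dimethylhydroxylamine hydrochloride, Et3N, toluene, 60 °C) should give the N-methoxy-N-methylamide aldehyde F1. NaBH4 in MeOH at 0 °C should reduce its C9 aldehyde to the neopentyl alcohol F2. Pre-mixed PPh3, I2 and imidazole in toluene at 80 °C should convert this into the neopentyl iodide F3. Iodine–lithium exchange with t-BuLi (Et2O–pentane, −78 °C) followed by intramolecular acylation of the alkyllithium by the amide should then close ring B at C8–C9 and give 15.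

Step 4. The trisubstituted enal may react too slowly, the silyloxy diene may add to the formyl group in a Mukaiyama aldol sense, or facial discrimination by the catalyst may be poor. The fallback replaces catalyst control by resolution, sets out from 5 and 7 and comes back at 9. An EtAlCl2-promoted Diels–Alder reaction (CH2Cl2, −78 °C) should give the racemic cycloadduct, that is 8 together with its enantiomer F4. The same acidic hydrolysis should give racemic keto aldehyde, that is 9 together with its enantiomer F5. Condensation of the formyl group with (1R,2R)-N,N′-dimethyl-1,2-diphenylethane-1,2-diamine (MgSO4, Et2O) should give the diastereomeric imidazolidines F6 (from 9) and F7 (from F5). These are separated by chromatography, and mild aqueous acid should hydrolyse F6 back to enantiopure 9.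

Step 5. Regiocontrol of the trans-hydrostannation may erode at the hindered alkyne, or the tin hydride may reduce the formyl group. The fallback installs the iodide before ring A is made, by aluminium hydride chemistry directed by a primary alcohol; it sets out from 3 and comes back at 11. Reduction of 3 with NaBH4 and CeCl3·7H2O in MeOH (Luche reduction) should give the propargylic alcohol F8. Trans-hydroalumination with NaAlH2(OCH2CH2OCH3)2 in THF followed by I2 should give the (Z)-3-iodoallylic alcohol F9. MnO2 in CH2Cl2 should oxidise it to the (Z)-3-iodoenal F10. Wittig reaction with 4 should give the (2E,4Z)-iododienal F11. The catalysed Diels–Alder reaction of F11 with 7 under the conditions of step 4 should give the silyl enol ether cycloadduct F12, which the same acidic hydrolysis should convert into 11.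

**Further compounds**
F1 | step 8 | N-methoxy-N-methylamide analogue of 12 (C7–I replaced by C7–C(=O)N(OCH3)CH3, same configuration and Z geometry) | CC(C)(C)[Si](C)(C)OC=1CC[C@](C)(C=O)[C@@H](/C=C(\C(=O)N(C)OC)C(C)(C)O[Si](C)(C)C(C)(C)C)C=1C
F2 | step 8 | C9 primary alcohol from F1 (formyl reduced to hydroxymethyl) | CC(C)(C)[Si](C)(C)OC=1CC[C@](C)(CO)[C@@H](/C=C(\C(=O)N(C)OC)C(C)(C)O[Si](C)(C)C(C)(C)C)C=1C
F3 | step 8 | C9 neopentyl iodide from F2 (hydroxymethyl replaced by iodomethyl) | CC(C)(C)[Si](C)(C)OC=1CC[C@](C)(CI)[C@@H](/C=C(\C(=O)N(C)OC)C(C)(C)O[Si](C)(C)C(C)(C)C)C=1C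
F4 | step 4 | enantiomer of cycloadduct 8, (1R,6S) | CC(C)(C)[Si](C)(C)OC1=CC[C@@](C)(C=O)[C@H](C#CC(C)(C)O[Si](C)(C)C)C1C
F5 | step 4 | enantiomer of keto aldehyde 9, (1R,2S) | O=C1CC[C@@](C)(C=O)[C@H](C#CC(C)(C)O)C1C
F6 | step 4 | (4R,5R)-1,3-dimethyl-4,5-diphenylimidazolidin-2-yl aminal of 9 | CN1[C@H](c2ccccc2)[C@H](N(C)C1[C@@]3(C)CCC(=O)C(C)[C@@H]3C#CC(C)(C)O)c1ccccc1
F7 | step 4 | (4R,5R)-1,3-dimethyl-4,5-diphenylimidazolidin-2-yl aminal of F5 | CN1[C@H](c2ccccc2)[C@H](N(C)C1[C@]3(C)CCC(=O)C(C)[C@H]3C#CC(C)(C)O)c1ccccc1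
F8 | step 5 | 4-methyl-4-(trimethylsilyloxy)pent-2-yn-1-ol | OCC#CC(C)(C)O[Si](C)(C)C
F9 | step 5 | (2Z)-3-iodo-4-methyl-4-(trimethylsilyloxy)pent-2-en-1-ol | OC/C=C(\I)C(C)(C)O[Si](C)(C)C
F10 | step 5 | (2Z)-3-iodo-4-methyl-4-(trimethylsilyloxy)pent-2-enal | O=C/C=C(\I)C(C)(C)O[Si](C)(C)C
F11 | step 5 | (2E,4Z)-5-iodo-2,6-dimethyl-6-(trimethylsilyloxy)hepta-2,4-dienal | O=C/C(C)=C/C=C(\I)C(C)(C)O[Si](C)(C)C
F12 | step 5 | (1S,6R)-4-(tert-butyldimethylsilyloxy)-6-[(1Z)-2-iodo-3-methyl-3-(trimethylsilyloxy)but-1-en-1-yl]-1,5-dimethylcyclohex-3-ene-1-carbaldehyde | CC(C)(C)[Si](C)(C)OC1=CC[C@](C)(C=O)[C@@H](/C=C(\I)C(C)(C)O[Si](C)(C)C)C1C
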